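**Retrosynthetic overview**

1. The target is ent-epiafzelechin-(4β→8)-epiafzelechin-(4α→8)-(2S,3S,4R)-flavan-3,4-diol: top unit 2S,3S,4R, middle unit 2R,3R,4S, bottom unit 2S,3S,4R. The last operations are deprotections (one pivalate, two silyl ethers, ten benzyl ethers).
2. Key disconnection: the bond C4(top)–C8(middle) together with ring C of the top unit. That ring (O1–C2–C3–C4–C4a–C8a) carries 2-aryl, 3-O and 4-aryl all cis, which is the endo adduct of an (E)-o-quinone methide O1=C8a–C4a=C4 with a (Z)-alkene C2=C3. The top unit therefore enters as an O-Boc salicylaldehyde (ring A plus C4) and a (Z)-enol pivalate (C2, C3, ring B); the C8-lithiated dimer attacks the aldehyde carbon, and the ortho O-Boc group turns the adduct into the quinone methide.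
3. Dimer: C4(middle)–C8(bottom) by addition of the C8-metalated bottom unit to a (2S)-flavanone. C2 then relays to C4 (hydroboration anti to the aryl group) and to C3 (oxidation, bulky hydride).
4. Bottom unit: from the (2R)-flavanone through the flav-3-ene, hydroboration, inversion at C3 and DDQ/water oxidation at C4.
5. Ring order: rings A and C of the bottom and middle units come from one chromone (ring B by Rh-catalysed conjugate arylation, either ligand antipode); ring C of the top unit is formed last, in the key step.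

Key step: step 21

**Remarks**
- α and β refer to the usual flavan drawing (ring A at the left, O1 at the upper right, C2→C4 clockwise): β points to the viewer, α away.
- Assumed commercial: 5,7-dihydroxychromone, 2,4,6-trihydroxybenzaldehyde, [4-(benzyloxy)phenyl]boronic acid, 1-(benzyloxy)-4-ethynylbenzene, pivalic acid.
- The ligand antipode for each flavanone is to be assigned on the first run.
- The π-facial outcome of step 21 rests on a steric model, not on precedent; it is the main risk and has a known-chemistry fallback.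

**Route**

Step 1
Reactants: 1 5,7-dihydroxy-4H-chromen-4-one
Product: 2 5,7-bis(benzyloxy)-4H-chromen-4-one
Conditions: BnBr (excess), K2CO3, DMF, 70 °C
Reagents that add atoms: benzyl bromide, BrCc1ccccc1
Why: Williamson ether synthesis; heat and excess reagent are needed for the hydrogen-bonded 5-hydroxyl.

Step 2
Reactants: 2 5,7-bis(benzyloxy)-4H-chromen-4-one; 3 [4-(benzyloxy)phenyl]boronic acid
Product: 4 (2R)-5,7-bis(benzyloxy)-2-[4-(benzyloxy)phenyl]chroman-4-one (aryl β)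
Conditions: [Rh(OH)(cod)]2 (cat.), MeO-F12-BIPHEP (antipode giving 2R), toluene/H2O, 40 °C
Reagents that add atoms: none
Why: Rh-catalysed asymmetric 1,4-addition of an arylboronic acid to a chromone (Hayashi–Miyaura reaction); the chiral bisphosphine selects the face of C2=C3 and sets C2.

Step 3
Reactants: 2 5,7-bis(benzyloxy)-4H-chromen-4-one; 3 [4-(benzyloxy)phenyl]boronic acid
Product: 5 (2S)-5,7-bis(benzyloxy)-2-[4-(benzyloxy)phenyl]chroman-4-one (aryl α)
Conditions: [Rh(OH)(cod)]2 (cat.), MeO-F12-BIPHEP (other antipode), toluene/H2O, 40 °C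
Reagents that add atoms: none
Why: The same Hayashi–Miyaura conjugate arylation with the mirror-image ligand sets C2 of the future middle unit.

Step 4
Reactants: 4 (2R)-flavanone
Product: 6 (2R,4R)-5,7-bis(benzyloxy)-2-[4-(benzyloxy)phenyl]chroman-4-ol (2,4-cis expected as the main isomer)
Conditions: NaBH4, THF/MeOH, 0 °C
Reagents that add atoms: none
Why: Hydride reduction of the aryl ketone; the C4 configuration is irrelevant because C4 becomes sp2 in step 5.

Step 5
Reactants: 6 (2R,4R)-flavan-4-ol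
Product: 7 (2R)-5,7-bis(benzyloxy)-2-[4-(benzyloxy)phenyl]-2H-chromene
Conditions: Burgess reagent, toluene, 50 °C
Reagents that add atoms: none
Why: Burgess dehydration (syn elimination of the sulfamate) under neutral conditions spares the acid-sensitive electron-rich ring and C2.

Step 6
Reactants: 7 (2R)-flav-3-ene
Product: 9 (2S,3R)-5,7-bis(benzyloxy)-2-[4-(benzyloxy)phenyl]chroman-3-ol (2,3-trans; 2β-aryl 3α-OH), via alkylborane 8 (not isolated)
Conditions: BH3·THF, THF, 0 °C → rt; then NaOH, H2O2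
Reagents that add atoms: hydrogen peroxide, OO (hydroxyl oxygen); borane, B (boron of 8 only)
Why: Brown hydroboration–oxidation; boron adds to C3 from the face opposite the C2 aryl group and is replaced by OH with retention.

Step 7
Reactants: 9 (2S,3R)-flavan-3-ol
Product: 10 (2S)-5,7-bis(benzyloxy)-2-[4-(benzyloxy)phenyl]chroman-3-one
Conditions: Dess–Martin periodinane, NaHCO3, CH2Cl2, rt
Reagents that add atoms: none
Why: Dess–Martin oxidation under buffered neutral conditions keeps the enolisable C2 stereocentre.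

Step 8
Reactants: 10 (2S)-flavan-3-one
Product: 11 (2S,3S)-5,7-bis(benzyloxy)-2-[4-(benzyloxy)phenyl]chroman-3-ol (2,3-cis; tri-O-benzyl-ent-epiafzelechin)
Conditions: LiBH(s-Bu)3, LiBr, THF, −78 °C
Reagents that add atoms: none
Why: The bulky hydride attacks the face opposite the C2 aryl group and gives the 3β alcohol, the known trans-to-cis inversion of flavan-3-ols.

Step 9
Reactants: 11 (2S,3S)-flavan-3-ol
Product: 12 (2S,3S,4R)-5,7-bis(benzyloxy)-2-[4-(benzyloxy)phenyl]chromane-3,4-diol (3β,4α)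
Conditions: DDQ, CH2Cl2/H2O, rt
Reagents that add atoms: water, O
Why: DDQ benzylic oxidation; hydride is abstracted from C4 of the electron-rich ring A and water adds to the cation trans to the C3 hydroxyl and the C2 aryl group.

Step 10
Reactants: 12 (2S,3S,4R)-diol
Product: 13 3,4-bis-O-(tert-butyldimethylsilyl) ether of 12
Conditions: TBSCl, imidazole, DMAP (cat.), DMF, 40 °C
Reagents that add atoms: tert-butyldimethylsilyl chloride, CC(C)(C)[Si](C)(C)Cl
Why: Silylation masks the ionisable benzylic C4 oxygen for the base-only steps that follow.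

Step 11
Reactants: 13 bis-silyl ether
Product: 14 8-bromo derivative of 13
Conditions: NBS, CH2Cl2, −40 → 0 °C
Reagents that add atoms: N-bromosuccinimide, BrN1C(=O)CCC1=O
Why: Electrophilic aromatic bromination goes to C8, between O1 and 7-OBn, as is usual for 5,7-dialkoxyflavans.

Step 12
Reactants: 14 bottom-unit bromide; 5 (2S)-flavanone
Product: 17 dimer flav-3-ene (middle unit 2α-aryl-2H-chromene joined at C4 to C8 of the bottom unit), via aryllithium 15 (not isolated), via carbinol 16 (not isolated)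
Conditions: t-BuLi (2 equiv), THF, −78 °C; anhydrous CeCl3; 5, −78 → 0 °C; aqueous work-up; Burgess reagent, toluene, rt → 50 °C
Reagents that add atoms: tert-butyllithium, [Li]C(C)(C)C (lithium of 15 only)
Why: Br–Li exchange and CeCl3-mediated carbonyl addition (the organocerium reagent suppresses enolisation and ring opening of the flavanone) form C4(middle)–C8(bottom), and Burgess dehydration of the tertiary doubly benzylic carbinol gives the 4-arylflav-3-ene with C2 untouched.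

Step 13
Reactants: 17 dimer flav-3-ene
Product: 19 dimer 3β-alcohol (middle unit 2α-aryl 3β-OH 4α-aryl), via alkylborane 18 (not isolated)
Conditions: BH3·THF (excess), THF, 0 °C → rt; then NaOH, H2O2
Reagents that add atoms: hydrogen peroxide, OO (hydroxyl oxygen); borane, B (boron of 18 only)
Why: Hydroboration–oxidation; H and B add syn from the β face, opposite the C2 aryl group, so that C4–H is β and the bottom-unit aryl group is α (cis to the C2 aryl group).

Step 14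
Reactants: 19 dimer 3β-alcohol
Product: 20 dimer 3-ketone (middle unit 2α,4α-diaryl)
Conditions: Dess–Martin periodinane, NaHCO3, CH2Cl2, rt
Reagents that add atoms: none
Why: Dess–Martin oxidation; neutral conditions preserve the two enolisable centres C2 and C4.

Step 15
Reactants: 20 dimer 3-ketone
Product: 21 dimer 3α-alcohol (all-cis middle unit: 2α-aryl 3α-OH 4α-aryl)
Conditions: LiBH(s-Bu)3, LiBr, THF, −78 °C
Reagents that add atoms: none
Why: The hydride enters from the β face, opposite both cis aryl groups, so the hydroxyl ends on the α face (the flavan-3-one reduction of step 8 with a second flanking aryl group).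

Step 16
Reactants: 21 dimer 3α-alcohol
Product: 22 3-O-benzyl ether of 21
Conditions: NaH, BnBr, Bu4NI (cat.), DMF, 0 °C → rt
Reagents that add atoms: benzyl bromide, BrCc1ccccc1
Why: Williamson ether synthesis; the ether survives organolithium chemistry and leaves in the final hydrogenolysis.

Step 17
Reactants: 22 dimer benzyl ether
Product: 23 dimer bromide (bromine at C8 of the middle unit)
Conditions: NBS, CH2Cl2, −40 → 0 °C
Reagents that add atoms: N-bromosuccinimide, BrN1C(=O)CCC1=O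
Why: Electrophilic aromatic bromination at the only free position between O1 and an OBn group; both C6 positions lie between two OBn groups and C8 of the bottom unit is occupied.

Step 18
Reactants: 24 2,4,6-trihydroxybenzaldehyde
Product: 25 2,4-bis(benzyloxy)-6-hydroxybenzaldehyde
Conditions: BnBr (2 equiv), K2CO3, DMF, rt
Reagents that add atoms: benzyl bromide, BrCc1ccccc1
Why: Williamson ether synthesis; the hydroxyl hydrogen-bonded to the formyl group is the least reactive and stays free.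

Step 19
Reactants: 25 2,4-bis(benzyloxy)-6-hydroxybenzaldehyde
Product: 26 3,5-bis(benzyloxy)-2-formylphenyl tert-butyl carbonate
Conditions: Boc2O, i-Pr2NEt, DMAP (cat.), THF, rt
Reagents that add atoms: di-tert-butyl dicarbonate, CC(C)(C)OC(=O)OC(=O)OC(C)(C)C
Why: DMAP-catalysed acylation of the phenol gives the aryl carbonate that later serves as the internal leaving-group donor.

Step 20
Reactants: 27 1-(benzyloxy)-4-ethynylbenzene; 28 2,2-dimethylpropanoic acid
Product: 29 (Z)-2-[4-(benzyloxy)phenyl]ethenyl 2,2-dimethylpropanoate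
Conditions: Ru(2-methylallyl)2(dppb) (cat.), toluene, 50 °C
Reagents that add atoms: none
Why: Ru-catalysed anti-Markovnikov addition of a carboxylic acid to a terminal alkyne via a vinylidene complex, which gives the (Z)-enol ester.

Step 21
Reactants: 23 dimer bromide; 26 O-Boc salicylaldehyde; 29 (Z)-enol pivalate
Product: 33 protected trimer with top-unit 3-O-pivalate (top unit 2β-aryl 3β-O 4β-aryl), via aryllithium 30 (not isolated), via phenoxide carbonate 31 (not isolated), via o-quinone methide 32 (not isolated)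
Conditions: t-BuLi (2 equiv), THF, −78 °C; 26, −78 °C; then 29 (4 equiv), MgBr2·OEt2, −78 °C → rt
Reagents that add atoms: tert-butyllithium, [Li]C(C)(C)C (lithium of 30 and 31 only)
Why: Proposed new method: Br–Li exchange gives 30, which adds to the aldehyde carbon of 26 (this bond is C4(top)–C8(middle)); the adduct takes over the ortho Boc group to give 31, and with MgBr2 the phenoxide expels tert-butyl carbonate to form the (E)-o-quinone methide 32 (O1=C8a–C4a=C4), which is trapped by 29. The closest known chemistry is the three-component assembly of chromans from O-Boc salicylaldehydes, organometallics and enol ethers, and the [4+2] addition of o-quinone methides to 4-alkoxystyrenes giving 2,4-cis-flavans; new is a β-acyloxystyrene as the 2π partner. Ring C of the top unit closes by a concerted suprafacial inverse-electron-demand hetero-Diels–Alder reaction (bonds C3–C4 and O1–C2), the aryl-bearing carbon going to oxygen because the 4-benzyloxyphenyl group stabilises positive charge better than the pivaloyloxy group. C2 and C3 are cis because the Z geometry of 29 is transferred stereospecifically, and C4 is cis to both because the (E)-methide (aryl anti to the carbonyl) is approached endo by both alkene substituents. The step also needs π-facial selectivity relative to the dimer: in the working model the twisted C8 aryl group turns its rigid pyran flank (O1–C2 with the α-aryl group) to the open hydrogen side of the methide and its 7-OBn flank towards the peri 5-OBn group, so the alkene passes the face from which the all-α substituents of the middle unit point away, which gives the 4β top unit. This bias is expected to be moderate, and the all-cis isomer built on the other face is the by-product to be separated.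

Step 22
Reactants: 33 trimer pivalate
Product: 34 protected trimer with free top-unit 3β-hydroxyl
Conditions: i-Bu2AlH, CH2Cl2, −78 °C; aq. potassium sodium tartrate
Reagents that add atoms: none
Why: Reductive cleavage of the hindered pivalate by hydride; benzyl and silyl ethers are inert.

Step 23
Reactants: 34 trimer alcohol
Product: 35 deca-O-benzyl trimer with free bottom-unit 3,4-diol
Conditions: Bu4NF, THF, 0 °C → rt
Reagents that add atoms: none
Why: Fluoride-mediated desilylation; with all phenols still benzylated the benzylic C4 alcohol is not prone to ionise.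

Step 24
Reactants: 35 deca-O-benzyl trimer
Product: 36 CNP0159291.1
Conditions: H2 (1 atm), Pd(OH)2/C, THF/MeOH/H2O, rt
Reagents that add atoms: none
Why: Hydrogenolysis of the ten benzyl ethers under neutral conditions; a short reaction time and the absence of acid should keep the benzylic C4 hydroxyl of the bottom unit.

**Compound list**

1 | 5,7-dihydroxy-4H-chromen-4-one | O=c1ccoc2cc(O)cc(O)c12 | starting material
2 | 5,7-bis(benzyloxy)-4H-chromen-4-one | O=c1ccoc2cc(OCc3ccccc3)cc(OCc3ccccc3)c12 | intermediate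
3 | [4-(benzyloxy)phenyl]boronic acid | OB(O)c1ccc(OCc2ccccc2)cc1 | starting material
4 | (2R)-5,7-bis(benzyloxy)-2-[4-(benzyloxy)phenyl]chroman-4-one | O=C1C[C@H](c2ccc(OCc3ccccc3)cc2)Oc2cc(OCc3ccccc3)cc(OCc3ccccc3)c12 | intermediate
5 | (2S)-5,7-bis(benzyloxy)-2-[4-(benzyloxy)phenyl]chroman-4-one | O=C1C[C@@H](c2ccc(OCc3ccccc3)cc2)Oc2cc(OCc3ccccc3)cc(OCc3ccccc3)c12 | intermediate
6 | (2R,4R)-5,7-bis(benzyloxy)-2-[4-(benzyloxy)phenyl]chroman-4-ol | c1c(OCc5ccccc5)cc(OCc5ccccc5)c2c1O[C@@H](c1ccc(OCc5ccccc5)cc1)C[C@H]2O | intermediate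
7 | (2R)-5,7-bis(benzyloxy)-2-[4-(benzyloxy)phenyl]-2H-chromene | c1c(OCc5ccccc5)cc(OCc5ccccc5)c2c1O[C@@H](c1ccc(OCc5ccccc5)cc1)C=C2 | intermediate
8 | C3 alkylborane of 7 (2β-aryl, 3α-boryl; not isolated) | c1c(OCc5ccccc5)cc(OCc5ccccc5)c2c1O[C@@H](c1ccc(OCc5ccccc5)cc1)[C@H](B)C2 | intermediate
9 | (2S,3R)-5,7-bis(benzyloxy)-2-[4-(benzyloxy)phenyl]chroman-3-ol | c1c(OCc5ccccc5)cc(OCc5ccccc5)c2c1O[C@@H](c1ccc(OCc5ccccc5)cc1)[C@H](O)C2 | intermediate
10 | (2S)-5,7-bis(benzyloxy)-2-[4-(benzyloxy)phenyl]chroman-3-one | c1c(OCc5ccccc5)cc(OCc5ccccc5)c2c1O[C@@H](c1ccc(OCc5ccccc5)cc1)C(=O)C2 | intermediate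
11 | (2S,3S)-5,7-bis(benzyloxy)-2-[4-(benzyloxy)phenyl]chroman-3-ol | c1c(OCc5ccccc5)cc(OCc5ccccc5)c2c1O[C@@H](c1ccc(OCc5ccccc5)cc1)[C@@H](O)C2 | intermediate
12 | (2S,3S,4R)-5,7-bis(benzyloxy)-2-[4-(benzyloxy)phenyl]chromane-3,4-diol | c1c(OCc5ccccc5)cc(OCc5ccccc5)c2c1O[C@@H](c1ccc(OCc5ccccc5)cc1)[C@@H](O)[C@@H]2O | intermediate
13 | 3,4-bis-O-(tert-butyldimethylsilyl) ether of 12 (2β-aryl, 3β-OTBS, 4α-OTBS) | c1c(OCc5ccccc5)cc(OCc5ccccc5)c2c1O[C@@H](c1ccc(OCc5ccccc5)cc1)[C@@H](O[Si](C)(C)C(C)(C)C)[C@@H]2O[Si](C)(C)C(C)(C)C | intermediate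
14 | 8-bromo derivative of 13 | Brc1c(OCc5ccccc5)cc(OCc5ccccc5)c2c1O[C@@H](c1ccc(OCc5ccccc5)cc1)[C@@H](O[Si](C)(C)C(C)(C)C)[C@@H]2O[Si](C)(C)C(C)(C)C | intermediate
15 | 8-lithio derivative of 13 (not isolated) | [Li]c1c(OCc5ccccc5)cc(OCc5ccccc5)c2c1O[C@@H](c1ccc(OCc5ccccc5)cc1)[C@@H](O[Si](C)(C)C(C)(C)C)[C@@H]2O[Si](C)(C)C(C)(C)C | intermediate
16 | dimer carbinol: middle-unit 4-hydroxy-4-aryl flavan, C4 epimers, aryl = C8 of bottom unit (not isolated) | c5ccccc5COc1ccc([C@H]2Oc3c(c(OCc5ccccc5)cc(OCc5ccccc5)c3)C(O)(c3c(OCc5ccccc5)cc(OCc5ccccc5)c4c3O[C@@H](c3ccc(OCc5ccccc5)cc3)[C@@H](O[Si](C)(C)C(C)(C)C)[C@@H]4O[Si](C)(C)C(C)(C)C)C2)cc1 | intermediate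
17 | dimer flav-3-ene: middle-unit 2α-aryl-2H-chromene bonded at C4 to C8 of bottom unit | c5ccccc5COc1ccc([C@H]2Oc3c(c(OCc5ccccc5)cc(OCc5ccccc5)c3)C(c3c(OCc5ccccc5)cc(OCc5ccccc5)c4c3O[C@@H](c3ccc(OCc5ccccc5)cc3)[C@@H](O[Si](C)(C)C(C)(C)C)[C@@H]4O[Si](C)(C)C(C)(C)C)=C2)cc1 | intermediate
18 | dimer C3 alkylborane (middle unit 2α-aryl, 3β-boryl, 4α-aryl; not isolated) | c5ccccc5COc1ccc([C@H]2Oc3c(c(OCc5ccccc5)cc(OCc5ccccc5)c3)[C@@H](c3c(OCc5ccccc5)cc(OCc5ccccc5)c4c3O[C@@H](c3ccc(OCc5ccccc5)cc3)[C@@H](O[Si](C)(C)C(C)(C)C)[C@@H]4O[Si](C)(C)C(C)(C)C)[C@@H]2B)cc1 | intermediate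
19 | dimer 3β-alcohol (middle unit 2α-aryl, 3β-OH, 4α-aryl) | c5ccccc5COc1ccc([C@H]2Oc3c(c(OCc5ccccc5)cc(OCc5ccccc5)c3)[C@@H](c3c(OCc5ccccc5)cc(OCc5ccccc5)c4c3O[C@@H](c3ccc(OCc5ccccc5)cc3)[C@@H](O[Si](C)(C)C(C)(C)C)[C@@H]4O[Si](C)(C)C(C)(C)C)[C@@H]2O)cc1 | intermediate
20 | dimer 3-ketone (middle unit 2α,4α-diaryl) | c5ccccc5COc1ccc([C@H]2Oc3c(c(OCc5ccccc5)cc(OCc5ccccc5)c3)[C@@H](c3c(OCc5ccccc5)cc(OCc5ccccc5)c4c3O[C@@H](c3ccc(OCc5ccccc5)cc3)[C@@H](O[Si](C)(C)C(C)(C)C)[C@@H]4O[Si](C)(C)C(C)(C)C)C2=O)cc1 | intermediate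
21 | dimer 3α-alcohol (all-cis middle unit: 2α-aryl, 3α-OH, 4α-aryl) | c5ccccc5COc1ccc([C@H]2Oc3c(c(OCc5ccccc5)cc(OCc5ccccc5)c3)[C@@H](c3c(OCc5ccccc5)cc(OCc5ccccc5)c4c3O[C@@H](c3ccc(OCc5ccccc5)cc3)[C@@H](O[Si](C)(C)C(C)(C)C)[C@@H]4O[Si](C)(C)C(C)(C)C)[C@H]2O)cc1 | intermediate
22 | 3-O-benzyl ether of 21 | c5ccccc5COc1ccc([C@H]2Oc3c(c(OCc5ccccc5)cc(OCc5ccccc5)c3)[C@@H](c3c(OCc5ccccc5)cc(OCc5ccccc5)c4c3O[C@@H](c3ccc(OCc5ccccc5)cc3)[C@@H](O[Si](C)(C)C(C)(C)C)[C@@H]4O[Si](C)(C)C(C)(C)C)[C@H]2OCc5ccccc5)cc1 | intermediate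
23 | dimer bromide (22 with bromine at C8 of the middle unit) | c5ccccc5COc1ccc([C@H]2Oc3c(c(OCc5ccccc5)cc(OCc5ccccc5)c3Br)[C@@H](c3c(OCc5ccccc5)cc(OCc5ccccc5)c4c3O[C@@H](c3ccc(OCc5ccccc5)cc3)[C@@H](O[Si](C)(C)C(C)(C)C)[C@@H]4O[Si](C)(C)C(C)(C)C)[C@H]2OCc5ccccc5)cc1 | intermediate
24 | 2,4,6-trihydroxybenzaldehyde | O=Cc1c(O)cc(O)cc1O | starting material
25 | 2,4-bis(benzyloxy)-6-hydroxybenzaldehyde | O=Cc1c(O)cc(OCc2ccccc2)cc1OCc1ccccc1 | intermediate
26 | 3,5-bis(benzyloxy)-2-formylphenyl tert-butyl carbonate | O=Cc1c(OC(=O)OC(C)(C)C)cc(OCc2ccccc2)cc1OCc1ccccc1 | intermediate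
27 | 1-(benzyloxy)-4-ethynylbenzene | C#Cc1ccc(OCc2ccccc2)cc1 | starting material
28 | 2,2-dimethylpropanoic acid | CC(C)(C)C(=O)O | starting material
29 | (Z)-2-[4-(benzyloxy)phenyl]ethenyl 2,2-dimethylpropanoate | CC(C)(C)C(=O)O/C=C\c1ccc(OCc2ccccc2)cc1 | intermediate
30 | dimer aryllithium (22 lithiated at C8 of the middle unit; not isolated) | c5ccccc5COc1ccc([C@H]2Oc3c(c(OCc5ccccc5)cc(OCc5ccccc5)c3[Li])[C@@H](c3c(OCc5ccccc5)cc(OCc5ccccc5)c4c3O[C@@H](c3ccc(OCc5ccccc5)cc3)[C@@H](O[Si](C)(C)C(C)(C)C)[C@@H]4O[Si](C)(C)C(C)(C)C)[C@H]2OCc5ccccc5)cc1 | intermediate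
31 | lithium phenoxide with benzylic tert-butyl carbonate (carbinol carbon epimers; not isolated) | c5ccccc5COc1ccc([C@H]2Oc3c(c(OCc5ccccc5)cc(OCc5ccccc5)c3C(OC(=O)OC(C)(C)C)c6c([O-])cc(OCc5ccccc5)cc6OCc5ccccc5)[C@@H](c3c(OCc5ccccc5)cc(OCc5ccccc5)c4c3O[C@@H](c3ccc(OCc5ccccc5)cc3)[C@@H](O[Si](C)(C)C(C)(C)C)[C@@H]4O[Si](C)(C)C(C)(C)C)[C@H]2OCc5ccccc5)cc1.[Li+] | intermediate
32 | (E)-o-quinone methide: 6-(arylmethylidene)-3,5-bis(benzyloxy)cyclohexa-2,4-dien-1-one, aryl = C8 of the middle unit (not isolated) | c5ccccc5COc1ccc([C@H]2Oc3c(c(OCc5ccccc5)cc(OCc5ccccc5)c3/C=C6/C(=O)C=C(OCc5ccccc5)C=C6OCc5ccccc5)[C@@H](c3c(OCc5ccccc5)cc(OCc5ccccc5)c4c3O[C@@H](c3ccc(OCc5ccccc5)cc3)[C@@H](O[Si](C)(C)C(C)(C)C)[C@@H]4O[Si](C)(C)C(C)(C)C)[C@H]2OCc5ccccc5)cc1 | intermediate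
33 | protected trimer, top-unit 3-O-pivalate (top unit 2β-aryl, 3β-OPiv, 4β-aryl) | c5ccccc5COc1ccc([C@H]2Oc3c(c(OCc5ccccc5)cc(OCc5ccccc5)c3[C@H]3c4c(OCc5ccccc5)cc(OCc5ccccc5)cc4O[C@@H](c4ccc(OCc5ccccc5)cc4)[C@H]3OC(=O)C(C)(C)C)[C@@H](c3c(OCc5ccccc5)cc(OCc5ccccc5)c4c3O[C@@H](c3ccc(OCc5ccccc5)cc3)[C@@H](O[Si](C)(C)C(C)(C)C)[C@@H]4O[Si](C)(C)C(C)(C)C)[C@H]2OCc5ccccc5)cc1 | intermediate
34 | protected trimer, free top-unit 3β-hydroxyl | c5ccccc5COc1ccc([C@H]2Oc3c(c(OCc5ccccc5)cc(OCc5ccccc5)c3[C@H]3c4c(OCc5ccccc5)cc(OCc5ccccc5)cc4O[C@@H](c4ccc(OCc5ccccc5)cc4)[C@H]3O)[C@@H](c3c(OCc5ccccc5)cc(OCc5ccccc5)c4c3O[C@@H](c3ccc(OCc5ccccc5)cc3)[C@@H](O[Si](C)(C)C(C)(C)C)[C@@H]4O[Si](C)(C)C(C)(C)C)[C@H]2OCc5ccccc5)cc1 | intermediate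
35 | deca-O-benzyl trimer, free top 3-OH and bottom 3,4-diol | c5ccccc5COc1ccc([C@H]2Oc3c(c(OCc5ccccc5)cc(OCc5ccccc5)c3[C@H]3c4c(OCc5ccccc5)cc(OCc5ccccc5)cc4O[C@@H](c4ccc(OCc5ccccc5)cc4)[C@H]3O)[C@@H](c3c(OCc5ccccc5)cc(OCc5ccccc5)c4c3O[C@@H](c3ccc(OCc5ccccc5)cc3)[C@@H](O)[C@@H]4O)[C@H]2OCc5ccccc5)cc1 | intermediate
36 | CNP0159291.1: ent-epiafzelechin-(4β→8)-epiafzelechin-(4α→8)-(2S,3S,4R)-3,4,5,7,4'-pentahydroxyflavan | Oc1ccc([C@H]2Oc3c(c(O)cc(O)c3[C@H]3c4c(O)cc(O)cc4O[C@@H](c4ccc(O)cc4)[C@H]3O)[C@@H](c3c(O)cc(O)c4c3O[C@@H](c3ccc(O)cc3)[C@@H](O)[C@@H]4O)[C@H]2O)cc1 | target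

**Step count and risks**

Total steps: 24. Longest linear sequence: 20 steps (1, 2, 4–17, 21–24).

Three steps most likely to fail:

1. Step 21 (Proposed new method). The cycloaddition may show poor π-facial selectivity relative to the dimer. The stabilised o-quinone methide may also be consumed by tert-butoxide addition, or the enol ester may transfer its acyl group, before [4+2] closure. A stepwise ionic path would erode the 2,3-cis relationship. Fallback (known chemistry, from 23, back to the route at 34): 23 is lithiated as before to 30, transmetalated with CeCl3 and added to flavanone 4, giving the trimer carbinol F1. Burgess dehydration gives the trimer flav-3-ene F2. Hydroboration (BH3·THF) through the alkylborane F3, then NaOH/H2O2, gives the 2,3-trans-3,4-trans alcohol F4, with the C4–H set opposite the C2 aryl group. Dess–Martin oxidation gives the ketone F5, and LiBH(s-Bu)3 at −78 °C gives 34. All three stereocentres of the top unit then descend from C2 of 4, at the cost of three more steps.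

2. Step 12. Enolisation and ring opening of the flavanone, or steric retardation of the carbonyl addition by the two ortho oxygens of the nucleophile, may outrun C–C bond formation. Fallback (from 5 and 14, back at 17): 5 is converted with Tf2O and 2,6-di-tert-butyl-4-methylpyridine into the enol triflate F6. Bromide 14 is lithiated and transmetalated with ZnCl2 to the arylzinc chloride F7. Negishi coupling (Pd2(dba)3, SPhos, THF, 50 °C) then gives 17 directly, with no carbonyl addition and no dehydration.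

3. Step 24. The benzylic C4 hydroxyl of the bottom unit may be lost by hydrogenolysis, or ionise once the phenols are free. Fallback (from 34, back at 36): the order of the last two steps is reversed. Hydrogenolysis of 34 (H2, Pd(OH)2/C) with the C4 oxygen still silylated gives the bis-silyl polyphenol F8. Buffered fluoride (Bu4NF/AcOH, THF, 0 °C) then releases 36, so that no free benzylic alcohol is exposed to the catalyst.

Further compounds
F1 | step 21 | trimer carbinol: top-unit 4-hydroxy-4-aryl flavan (2β-aryl, C4 epimers) on C8 of the middle unit of 22 | c5ccccc5COc1ccc([C@H]2Oc3c(c(OCc5ccccc5)cc(OCc5ccccc5)c3C3(O)c4c(OCc5ccccc5)cc(OCc5ccccc5)cc4O[C@@H](c4ccc(OCc5ccccc5)cc4)C3)[C@@H](c3c(OCc5ccccc5)cc(OCc5ccccc5)c4c3O[C@@H](c3ccc(OCc5ccccc5)cc3)[C@@H](O[Si](C)(C)C(C)(C)C)[C@@H]4O[Si](C)(C)C(C)(C)C)[C@H]2OCc5ccccc5)cc1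
F2 | step 21 | trimer flav-3-ene: top-unit 2β-aryl-2H-chromene bonded at C4 to C8 of the middle unit | c5ccccc5COc1ccc([C@H]2Oc3c(c(OCc5ccccc5)cc(OCc5ccccc5)c3C3c4c(OCc5ccccc5)cc(OCc5ccccc5)cc4O[C@@H](c4ccc(OCc5ccccc5)cc4)C=3)[C@@H](c3c(OCc5ccccc5)cc(OCc5ccccc5)c4c3O[C@@H](c3ccc(OCc5ccccc5)cc3)[C@@H](O[Si](C)(C)C(C)(C)C)[C@@H]4O[Si](C)(C)C(C)(C)C)[C@H]2OCc5ccccc5)cc1
F3 | step 21 | trimer C3 alkylborane (top unit 2β-aryl, 3α-boryl, 4β-aryl; not isolated) | c5ccccc5COc1ccc([C@H]2Oc3c(c(OCc5ccccc5)cc(OCc5ccccc5)c3[C@H]3c4c(OCc5ccccc5)cc(OCc5ccccc5)cc4O[C@@H](c4ccc(OCc5ccccc5)cc4)[C@@H]3B)[C@@H](c3c(OCc5ccccc5)cc(OCc5ccccc5)c4c3O[C@@H](c3ccc(OCc5ccccc5)cc3)[C@@H](O[Si](C)(C)C(C)(C)C)[C@@H]4O[Si](C)(C)C(C)(C)C)[C@H]2OCc5ccccc5)cc1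
F4 | step 21 | trimer 3α-alcohol (top unit 2β-aryl, 3α-OH, 4β-aryl; 2,3-trans-3,4-trans) | c5ccccc5COc1ccc([C@H]2Oc3c(c(OCc5ccccc5)cc(OCc5ccccc5)c3[C@H]3c4c(OCc5ccccc5)cc(OCc5ccccc5)cc4O[C@@H](c4ccc(OCc5ccccc5)cc4)[C@@H]3O)[C@@H](c3c(OCc5ccccc5)cc(OCc5ccccc5)c4c3O[C@@H](c3ccc(OCc5ccccc5)cc3)[C@@H](O[Si](C)(C)C(C)(C)C)[C@@H]4O[Si](C)(C)C(C)(C)C)[C@H]2OCc5ccccc5)cc1
F5 | step 21 | trimer 3-ketone (top unit 2β,4β-diaryl) | c5ccccc5COc1ccc([C@H]2Oc3c(c(OCc5ccccc5)cc(OCc5ccccc5)c3[C@H]3c4c(OCc5ccccc5)cc(OCc5ccccc5)cc4O[C@@H](c4ccc(OCc5ccccc5)cc4)C3=O)[C@@H](c3c(OCc5ccccc5)cc(OCc5ccccc5)c4c3O[C@@H](c3ccc(OCc5ccccc5)cc3)[C@@H](O[Si](C)(C)C(C)(C)C)[C@@H]4O[Si](C)(C)C(C)(C)C)[C@H]2OCc5ccccc5)cc1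
F6 | step 12 | (2S)-5,7-bis(benzyloxy)-2-[4-(benzyloxy)phenyl]-2H-chromen-4-yl trifluoromethanesulfonate | FC(F)(F)S(=O)(=O)OC1=C[C@@H](c2ccc(OCc3ccccc3)cc2)Oc2cc(OCc3ccccc3)cc(OCc3ccccc3)c12
F7 | step 12 | arylzinc chloride from 14 (zinc at C8; not isolated) | Cl[Zn]c1c(OCc5ccccc5)cc(OCc5ccccc5)c2c1O[C@@H](c1ccc(OCc5ccccc5)cc1)[C@@H](O[Si](C)(C)C(C)(C)C)[C@@H]2O[Si](C)(C)C(C)(C)C
F8 | step 24 | target with the bottom-unit 3,4-diol as bis(tert-butyldimethylsilyl) ether | Oc1ccc([C@H]2Oc3c(c(O)cc(O)c3[C@H]3c4c(O)cc(O)cc4O[C@@H](c4ccc(O)cc4)[C@H]3O)[C@@H](c3c(O)cc(O)c4c3O[C@@H](c3ccc(O)cc3)[C@@H](O[Si](C)(C)C(C)(C)C)[C@@H]4O[Si](C)(C)C(C)(C)C)[C@H]2O)cc1
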